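**Retrosynthetic overview**
- Target 21 ← bis-silyl ether 20 (fluoride) ← aryl 1,1-dimethylpropargyl ether 19 by gold-catalysed 6-endo hydroarylation. The plan rests on ring B: the dimethylpyran is fused across C4'(O)–C5' (linear), C5' is the free CH ortho to O4' and para to O2', and C3' lies between O2' and O4'.
- 19 ← chromone 9 + arylboronic acid 17 by rhodium-catalysed asymmetric 1,4-addition, which sets C2. The propargyl ether is put on ring B beforehand, so no base meets the flavanone; the alkyne travels as its C-trimethylsilyl derivative.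
- 9 ← symmetric acetophenone 1: ring C (pyranone) is closed first, then 5-O-prenylation and a para-Claisen–Cope shift place the prenyl group at C8.
- 17 ← 4-bromoresorcinol 10: O-propargylation para to Br, O-silylation, C-silylation, borylation.
- Ring order: ring C, then the C2 stereocentre, then the dimethylpyran on ring B last.

Key step: step 11

Assumption: 1 is bought. The (S)-bisphosphine (S)-MeO-F12-BIPHEP, (S)-6,6'-dimethoxy-2,2'-bis[bis(3,4,5-trifluorophenyl)phosphino]biphenyl, is taken to select the same enone face of a chromone as of cyclohex-2-enone, which corresponds to (2S); the (R)-ligand is used if the first run shows the opposite sense. TBS = tert-butyldimethylsilyl.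

**Step 1**
Reactants: 1 2',6'-dihydroxy-4'-methoxyacetophenone
Product: 3 5-hydroxy-7-methoxy-4H-chromen-4-one, via enaminone 2 (not isolated)
Conditions: Me2NCH(OMe)2, toluene, 90 °C; then conc. HCl, CH2Cl2, 40 °C
Reagents that add atoms: N,N-dimethylformamide dimethyl acetal, COC(OC)N(C)C
Why: Condensation of the methyl ketone with the amide acetal gives the enaminone, and acid-promoted oxa-Michael addition with loss of dimethylamine closes the pyranone (enaminone route to chromones); the ketone is symmetric, so either ortho hydroxyl gives the same chromone.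

**Step 2**
Reactants: 3 5-hydroxy-7-methoxy-4H-chromen-4-one; 4 prenyl bromide
Product: 5 7-methoxy-5-[(3-methylbut-2-en-1-yl)oxy]-4H-chromen-4-one
Conditions: K2CO3, DMF, 50 °C
Reagents that add atoms: none
Why: Williamson ether synthesis on the only hydroxyl; warming in a polar aprotic solvent overcomes the hydrogen bond to the C4 carbonyl and favours O- over C-alkylation.

**Step 3**
Reactants: 5 7-methoxy-5-[(3-methylbut-2-en-1-yl)oxy]-4H-chromen-4-one
Product: 8 5-hydroxy-7-methoxy-8-(3-methylbut-2-en-1-yl)-4H-chromen-4-one, via ortho-dienone 6 (not isolated), via para-dienone 7 (not isolated)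
Conditions: Eu(fod)3 (fod = 6,6,7,7,8,8,8-heptafluoro-2,2-dimethyloctane-3,5-dionate; 10 mol%), NaHCO3, PhCl, 85 °C
Reagents that add atoms: none
Why: Trivalent europium chelated between O5 and the C4 carbonyl accelerates the aromatic Claisen rearrangement to C6, and the 1,1-dimethylallyl dienone then undergoes Cope rearrangement to C8 and enolises (para-Claisen–Cope), so the prenyl group ends on the carbon next to O1 with the ring oxygen already fixed.

**Step 4**
Reactants: 8 5-hydroxy-7-methoxy-8-(3-methylbut-2-en-1-yl)-4H-chromen-4-one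
Product: 9 5-[(tert-butyldimethylsilyl)oxy]-7-methoxy-8-(3-methylbut-2-en-1-yl)-4H-chromen-4-one
Conditions: TBSOTf, 2,6-lutidine, CH2Cl2, 0 °C
Reagents that add atoms: tert-butyldimethylsilyl triflate, CC(C)(C)[Si](C)(C)OS(=O)(=O)C(F)(F)F
Why: O-silylation of a hydrogen-bonded phenol with a silyl triflate; it masks the O5–H/C4=O pair, which would otherwise bind the rhodium hydroxide of step 9 as an acetylacetonate-like chelate, and the group leaves with the other silyl ether in step 12.

**Step 5**
Reactants: 10 4-bromoresorcinol; 11 3-chloro-3-methylbut-1-yne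
Product: 12 2-bromo-5-[(2-methylbut-3-yn-2-yl)oxy]phenol
Conditions: K2CO3, KI, CuI (5 mol%), acetone, 50 °C
Reagents that add atoms: none
Why: Copper-catalysed propargylic O-alkylation of a phenol through the copper acetylide; the hydroxyl para to bromine is the less hindered one and its phenoxide the more nucleophilic, and the ether is made here because a phenoxide at O4' of the later flavanone could open ring C and racemise C2.

**Step 6**
Reactants: 12 2-bromo-5-[(2-methylbut-3-yn-2-yl)oxy]phenol
Product: 13 {2-bromo-5-[(2-methylbut-3-yn-2-yl)oxy]phenoxy}(tert-butyl)dimethylsilane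
Conditions: TBSCl, imidazole, DMF, rt
Reagents that add atoms: tert-butyldimethylsilyl chloride, CC(C)(C)[Si](C)(C)Cl
Why: Standard imidazole-mediated silylation of the remaining phenol; this bulky group later shields C3'.

**Step 7**
Reactants: 13 {2-bromo-5-[(2-methylbut-3-yn-2-yl)oxy]phenoxy}(tert-butyl)dimethylsilane
Product: 14 (2-bromo-5-{[2-methyl-4-(trimethylsilyl)but-3-yn-2-yl]oxy}phenoxy)(tert-butyl)dimethylsilane
Conditions: LiN(i-Pr)2 (1.05 equiv), THF, −78 °C; TMSCl, −78 °C to rt
Reagents that add atoms: chlorotrimethylsilane, C[Si](C)(C)Cl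
Why: Deprotonation of the terminal alkyne, by far the most acidic site, and C-silylation of the acetylide; the cap removes the acidic C–H before lithiation and keeps the alkyne out of the aryl–rhodium chemistry of step 9.

**Step 8**
Reactants: 14 (2-bromo-5-{[2-methyl-4-(trimethylsilyl)but-3-yn-2-yl]oxy}phenoxy)(tert-butyl)dimethylsilane
Product: 17 (2-[(tert-butyldimethylsilyl)oxy]-4-{[2-methyl-4-(trimethylsilyl)but-3-yn-2-yl]oxy}phenyl)boronic acid, via aryllithium 15 (not isolated), via lithium triisopropoxyborate 16 (not isolated)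
Conditions: B(OiPr)3 (1.5 equiv), THF/toluene, −78 °C, n-BuLi added last; then sat. aq. NH4Cl, rt
Reagents that add atoms: triisopropyl borate, CC(C)OB(OC(C)C)OC(C)C; water, O
Why: Bromine–lithium exchange with in-situ borate quench, so the ortho-silyloxy aryllithium is trapped before a 1,3 O-to-C silyl shift (retro-Brook) can occur, and mild hydrolysis gives the boronic acid.

**Step 9**
Reactants: 9 5-[(tert-butyldimethylsilyl)oxy]-7-methoxy-8-(3-methylbut-2-en-1-yl)-4H-chromen-4-one; 17 (2-[(tert-butyldimethylsilyl)oxy]-4-{[2-methyl-4-(trimethylsilyl)but-3-yn-2-yl]oxy}phenyl)boronic acid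
Product: 18 (S)-5-[(tert-butyldimethylsilyl)oxy]-2-(2-[(tert-butyldimethylsilyl)oxy]-4-{[2-methyl-4-(trimethylsilyl)but-3-yn-2-yl]oxy}phenyl)-7-methoxy-8-(3-methylbut-2-en-1-yl)chroman-4-one
Conditions: [Rh(OH)((S)-MeO-F12-BIPHEP)]2 (2.5 mol%), 17 (2.5 equiv), toluene/H2O 10:1, 40 °C, no added base
Reagents that add atoms: none
Why: Rhodium-catalysed asymmetric 1,4-addition of an arylboronic acid to a chromone (Hayashi–Miyaura reaction): the aryl–rhodium species (monovalent rhodium) inserts C2=C3 on the enone face left open by the C2-symmetric bisphosphine, which sets C2 as (S), and water protonates the rhodium enolate; the capped, doubly hindered alkyne and the prenyl alkene do not insert, and no base is present that could open ring C.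

**Step 10**
Reactants: 18 (S)-5-[(tert-butyldimethylsilyl)oxy]-2-(2-[(tert-butyldimethylsilyl)oxy]-4-{[2-methyl-4-(trimethylsilyl)but-3-yn-2-yl]oxy}phenyl)-7-methoxy-8-(3-methylbut-2-en-1-yl)chroman-4-one
Product: 19 (S)-5-[(tert-butyldimethylsilyl)oxy]-2-{2-[(tert-butyldimethylsilyl)oxy]-4-[(2-methylbut-3-yn-2-yl)oxy]phenyl}-7-methoxy-8-(3-methylbut-2-en-1-yl)chroman-4-one
Conditions: AgNO3 (10 mol%), acetone/CH2Cl2/H2O, rt
Reagents that add atoms: none
Why: Silver-catalysed protodesilylation of a trimethylsilyl alkyne, in which water attacks silicon of the silver-bound alkyne and the silver acetylide is protonated; the conditions are neutral, so the aryl silyl ethers and C2 are left alone.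

**Step 11**
Reactants: 19 (S)-5-[(tert-butyldimethylsilyl)oxy]-2-{2-[(tert-butyldimethylsilyl)oxy]-4-[(2-methylbut-3-yn-2-yl)oxy]phenyl}-7-methoxy-8-(3-methylbut-2-en-1-yl)chroman-4-one
Product: 20 (S)-5-[(tert-butyldimethylsilyl)oxy]-2-{7-[(tert-butyldimethylsilyl)oxy]-2,2-dimethyl-2H-chromen-6-yl}-7-methoxy-8-(3-methylbut-2-en-1-yl)chroman-4-one
Conditions: Ph3PAuNTf2 (3 mol%), dry CH2Cl2, rt
Reagents that add atoms: none
Why: The cationic complex of monovalent gold binds the terminal alkyne of the aryl 1,1-dimethylpropargyl ether, C5' of ring B attacks the terminal alkyne carbon in a Friedel–Crafts sense to give a vinylgold arenium ion, and rearomatisation with protodeauration releases the 2H-chromene and the catalyst. This is the known gold-catalysed intramolecular hydroarylation of aryl propargyl ethers to 2H-chromenes. The pyran ring closes 6-endo-dig and only the bond from C5' to the pyran CH carbon is made, since the O4'–CMe2 bond is already in place. No stereocentre is formed, and C2 is not touched because the medium is neutral and at room temperature. The step needs regioselectivity between the two carbons ortho to O4': C3' sits between O2' and O4' and is walled in by the 2'-O-TBS group and the gem-dimethyl carbon, whereas C5' is open and para to the donor O2', so linear closure at C5' is expected. It also needs chemoselectivity, which comes from ring A being deactivated by the C4 carbonyl, from the prenyl alkene having no free phenol beside it, and from the absence of any free hydroxyl that could add to the activated alkyne.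

**Step 12**
Reactants: 20 (S)-5-[(tert-butyldimethylsilyl)oxy]-2-{7-[(tert-butyldimethylsilyl)oxy]-2,2-dimethyl-2H-chromen-6-yl}-7-methoxy-8-(3-methylbut-2-en-1-yl)chroman-4-one
Product: 21 maackiaflavanone A, (S)-5-hydroxy-2-(7-hydroxy-2,2-dimethyl-2H-chromen-6-yl)-7-methoxy-8-(3-methylbut-2-en-1-yl)chroman-4-one
Conditions: HF·pyridine, pyridine, THF, 0 °C to rt
Reagents that add atoms: none
Why: Fluoride cleavage of both aryl silyl ethers under buffered, weakly acidic conditions, so no phenoxide forms at O2' that could open ring C and racemise C2; the chromene and prenyl alkenes are inert.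

**Compound list**
1 | 2',6'-dihydroxy-4'-methoxyacetophenone | CC(=O)c1c(O)cc(OC)cc1O | starting material
2 | (E)-3-(dimethylamino)-1-(2,6-dihydroxy-4-methoxyphenyl)prop-2-en-1-one | CN(C)/C=C/C(=O)c1c(O)cc(OC)cc1O | intermediate
3 | 5-hydroxy-7-methoxy-4H-chromen-4-one | COc1cc(O)c2c(c1)occc2=O | intermediate
4 | prenyl bromide (1-bromo-3-methylbut-2-ene) | CC(C)=CCBr | starting material
5 | 7-methoxy-5-[(3-methylbut-2-en-1-yl)oxy]-4H-chromen-4-one | COc1cc(OCC=C(C)C)c2c(c1)occc2=O | intermediate
6 | 7-methoxy-6-(2-methylbut-3-en-2-yl)-6H-chromene-4,5-dione (ortho-dienone) | O=C1C=COC2=C1C(=O)C(C(C)(C)C=C)C(OC)=C2 | intermediate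
7 | 7-methoxy-8-(3-methylbut-2-en-1-yl)-8H-chromene-4,5-dione (para-dienone) | O=C1C=COC2=C1C(=O)C=C(OC)C2CC=C(C)C | intermediate
8 | 5-hydroxy-7-methoxy-8-(3-methylbut-2-en-1-yl)-4H-chromen-4-one | COc1cc(O)c2c(c1CC=C(C)C)occc2=O | intermediate
9 | 5-[(tert-butyldimethylsilyl)oxy]-7-methoxy-8-(3-methylbut-2-en-1-yl)-4H-chromen-4-one | COc1cc(O[Si](C)(C)C(C)(C)C)c2c(c1CC=C(C)C)occc2=O | intermediate
10 | 4-bromoresorcinol | Oc1ccc(Br)c(O)c1 | starting material
11 | 3-chloro-3-methylbut-1-yne | CC(C)(Cl)C#C | starting material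
12 | 2-bromo-5-[(2-methylbut-3-yn-2-yl)oxy]phenol | Oc1cc(OC(C)(C)C#C)ccc1Br | intermediate
13 | {2-bromo-5-[(2-methylbut-3-yn-2-yl)oxy]phenoxy}(tert-butyl)dimethylsilane | CC(C)(C)[Si](C)(C)Oc1cc(OC(C)(C)C#C)ccc1Br | intermediate
14 | (2-bromo-5-{[2-methyl-4-(trimethylsilyl)but-3-yn-2-yl]oxy}phenoxy)(tert-butyl)dimethylsilane | CC(C)(C)[Si](C)(C)Oc1cc(OC(C)(C)C#C[Si](C)(C)C)ccc1Br | intermediate
15 | aryllithium from 14 (Li in place of Br) | CC(C)(C)[Si](C)(C)Oc1cc(OC(C)(C)C#C[Si](C)(C)C)ccc1[Li] | intermediate
16 | lithium aryl(triisopropoxy)borate from 15 | [Li+].CC(C)O[B-](OC(C)C)(OC(C)C)c1ccc(OC(C)(C)C#C[Si](C)(C)C)cc1O[Si](C)(C)C(C)(C)C | intermediate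
17 | (2-[(tert-butyldimethylsilyl)oxy]-4-{[2-methyl-4-(trimethylsilyl)but-3-yn-2-yl]oxy}phenyl)boronic acid | CC(C)(C)[Si](C)(C)Oc1cc(OC(C)(C)C#C[Si](C)(C)C)ccc1B(O)O | intermediate
18 | (S)-5-[(tert-butyldimethylsilyl)oxy]-2-(2-[(tert-butyldimethylsilyl)oxy]-4-{[2-methyl-4-(trimethylsilyl)but-3-yn-2-yl]oxy}phenyl)-7-methoxy-8-(3-methylbut-2-en-1-yl)chroman-4-one | COc1cc(O[Si](C)(C)C(C)(C)C)c2c(c1CC=C(C)C)O[C@H](c1ccc(OC(C)(C)C#C[Si](C)(C)C)cc1O[Si](C)(C)C(C)(C)C)CC2=O | intermediate
19 | (S)-5-[(tert-butyldimethylsilyl)oxy]-2-{2-[(tert-butyldimethylsilyl)oxy]-4-[(2-methylbut-3-yn-2-yl)oxy]phenyl}-7-methoxy-8-(3-methylbut-2-en-1-yl)chroman-4-one (key-step precursor) | COc1cc(O[Si](C)(C)C(C)(C)C)c2c(c1CC=C(C)C)O[C@H](c1ccc(OC(C)(C)C#C)cc1O[Si](C)(C)C(C)(C)C)CC2=O | intermediate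
20 | (S)-5-[(tert-butyldimethylsilyl)oxy]-2-{7-[(tert-butyldimethylsilyl)oxy]-2,2-dimethyl-2H-chromen-6-yl}-7-methoxy-8-(3-methylbut-2-en-1-yl)chroman-4-one (key-step product) | COc1cc(O[Si](C)(C)C(C)(C)C)c2c(c1CC=C(C)C)O[C@H](c1cc3c(cc1O[Si](C)(C)C(C)(C)C)OC(C)(C)C=C3)CC2=O | intermediate
21 | maackiaflavanone A, (2S) | COc1cc(O)c2c(c1CC=C(C)C)O[C@H](c1cc3c(cc1O)OC(C)(C)C=C3)CC2=O | target

**Step count**
Total: 12 steps. Longest linear sequence: 8 steps (steps 5–12 from 10; equally steps 1–4 and 9–12 from 1).

**Steps most likely to fail**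

Step 11. The ring may close at C3' in competition with C5', or the chromene may be lost to gold- or acid-promoted oligomerisation. The fallback sets out from 13 and comes back at 20. It moves the ring closure to the small ring B bromide, where there is no stereocentre, prenyl group or chromanone and a minor regioisomer can be removed by chromatography. Treating 13 with Ph3PAuNTf2 in CH2Cl2, or heating it in N,N-diethylaniline at 180 °C (thermal propargyl Claisen, 1,5-hydrogen shift and 6π-electrocyclisation), should give tert-butyl[(6-bromo-2,2-dimethyl-2H-chromen-7-yl)oxy]dimethylsilane F1. Bromine–lithium exchange with n-BuLi in the presence of B(OiPr)3 and mild hydrolysis should give {7-[(tert-butyldimethylsilyl)oxy]-2,2-dimethyl-2H-chromen-6-yl}boronic acid F2. Its asymmetric 1,4-addition to 9 under the conditions of step 9 should give 20 directly, so steps 7, 10 and 11 fall away.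

Step 9. Transmetalation of the hindered, electron-rich boronic acid may be slower than its protodeboronation, or the facial selectivity may fall short. The fallback sets out from 9 and 17 and comes back at 18. It gives up catalyst control for resolution: with the more active achiral complex [Rh(OH)(cod)]2 (cod = cycloocta-1,5-diene) in dioxane/H2O, 9 and 17 should give the racemic flavanone F3. Preparative HPLC on a polysaccharide chiral phase should separate it into 18 and the (R)-enantiomer F4, which is discarded.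

Step 5. Alkylation may take place at the hydroxyl ortho to bromine or at both hydroxyls. The fallback sets out from 10 and comes back at 13. It differentiates the two oxygens by acylation before the ether is made. Pivaloyl chloride (1.0 equiv) and pyridine in CH2Cl2 at −20 °C should acylate the unhindered hydroxyl to give 4-bromo-3-hydroxyphenyl pivalate F5. TBSCl and imidazole should give 4-bromo-3-[(tert-butyldimethylsilyl)oxy]phenyl pivalate F6. i-Bu2AlH in CH2Cl2 at −78 °C should remove the ester to give 4-bromo-3-[(tert-butyldimethylsilyl)oxy]phenol F7. Propargylation of F7 with 11 (DBU, CuCl2 (cat.), MeCN, −5 °C) should then give 13.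

**Further compounds**
F1 | step 11 | tert-butyl[(6-bromo-2,2-dimethyl-2H-chromen-7-yl)oxy]dimethylsilane | CC(C)(C)[Si](C)(C)Oc1cc2c(cc1Br)C=CC(C)(C)O2
F2 | step 11 | {7-[(tert-butyldimethylsilyl)oxy]-2,2-dimethyl-2H-chromen-6-yl}boronic acid | CC(C)(C)[Si](C)(C)Oc1cc2c(cc1B(O)O)C=CC(C)(C)O2
F3 | step 9 | racemic 18 | COc1cc(O[Si](C)(C)C(C)(C)C)c2c(c1CC=C(C)C)OC(c1ccc(OC(C)(C)C#C[Si](C)(C)C)cc1O[Si](C)(C)C(C)(C)C)CC2=O
F4 | step 9 | (R)-enantiomer of 18 | COc1cc(O[Si](C)(C)C(C)(C)C)c2c(c1CC=C(C)C)O[C@@H](c1ccc(OC(C)(C)C#C[Si](C)(C)C)cc1O[Si](C)(C)C(C)(C)C)CC2=O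
F5 | step 5 | 4-bromo-3-hydroxyphenyl pivalate | CC(C)(C)C(=O)Oc1ccc(Br)c(O)c1
F6 | step 5 | 4-bromo-3-[(tert-butyldimethylsilyl)oxy]phenyl pivalate | CC(C)(C)C(=O)Oc1ccc(Br)c(O[Si](C)(C)C(C)(C)C)c1
F7 | step 5 | 4-bromo-3-[(tert-butyldimethylsilyl)oxy]phenol | Oc1ccc(Br)c(O[Si](C)(C)C(C)(C)C)c1
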